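The readings are simulated on assumed constants, noise included.

At 12.0 h the ash run, which is this flask followed so far, reads G at 59% and X at 1%, and by 50.0 h G reads 52%, so the stretch to watch is where X fades.

| flask | X | L | Z | remark | time |
|---|---|---|---|---|---|
| ash | 0.40 M | 0.40 M | 2.5 equiv | the very flask that is asked about, followed so far |  |
| alder | 0.27 M | 0.27 M | 2.5 equiv | run made earlier |  |
| flask | 0.40 M | 0.40 M | 2.50 equiv |  | 4.0 d |

- ash (time / h: G / %, X / %): 2.50: 22, 38; 6.00: 46, 11; 12.0: 59, 1; 25.0: 50, 1; 50.0: 52, 0
- alder (time / d: G / %, X / %): 0.104: 23, 29; 0.250: 53, 5; 0.625: 54, 0; 1.67: 50, 2; 4.00: 53, 5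

(readings scatter by 2 percentage points)

- Q is single-handed; X and L are mirror images of each other, charged as a racemate, each of them at the stated concentration
- given per volume of solution although it is solid: Z
- the numbers in the tables scatter by 2 percentage points (one standard deviation)
- at the start none of Z is in solution
- the handed part of Q does not stay in what it makes, so the products of the two hands are mirror images too

* time, not beyond 4.0 d, at which the flask holds most G
* the amount of G, in percent of the X and L together charged, at that time

Whether X can fade at all is told by the reach of Z: counting one Z for each X or L used, the share of X and L together that the charge of Z can convert is the equivalents of Z divided by 2, here 125%. That is more than the whole charge, so X and L, not Z, are the limiting reagent in this flask. My own reckoning reads the peak of G off the ash readings, near where X fades, and adds no figure of its own. The forecast says “I expect a peak near X exhaustion” and gives 56% at 0.45 d.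

The flask gives 57.3% at 0.446 d, with X at 0.379%.

    Q + X → G (k = 0.310 L mol⁻¹ min⁻¹)
    Q + L → E (k = 0.180 L mol⁻¹ min⁻¹)
    X ⇌ L (k = 1.10 min⁻¹)
    G ⇌ E (k = 7.40 × 10⁻⁴ min⁻¹)
    Z ⇌ Q, rate k5*(cs5 - [Q]) while solid is left; crystals form when [Q] > cs5 (solubility = 0.130 M, k = 0.0140 min⁻¹)

The loss of G to E has a half-life of 0.65 d, forward rate alone, shorter than 4.0 d, and G stands at 50.0% at 4.00 d. The reach leaves 0.200 M of Z beyond what X and L take, and at that time this stands as Q at 0.130 M and undissolved Z at 0.0700 M. With 0.620 equiv of Z the reach is 31.0%, and that neighbour ends with G and E together at 31.0%, Z at 0% and X at 34.5%.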